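**Retrosynthetic overview**

1. Target ⇐ double formylation and debenzylation of the bis(benzyl) ether; gem-dimethylcyclopropane ⇐ C6=C7 alkene (CBr2, then Me2CuLi/MeI); oxepane C1–O bond ⇐ anti-hydroalkoxylation of the C1=C10 alkene by the phenol.
2. Key disconnection: C1–C5 and C9–C10, formed together by a rhodium-catalysed intramolecular (5+2) cycloaddition of an (E)-alkenylcyclopropane (C5=C6–C7, with C8 and C9 as the cyclopropane CH2 groups) and a tethered but-2-ynyl unit (C1≡C10–C14).
3. Enabling feature: the seven-membered carbocycle (C1, C5, C6, C7, C8, C9, C10) is fused to the cyclopentane along C1–C5 and carries its cyclopropane on the C6–C7 edge, exactly the bond that a vinylcyclopropane cycloaddition leaves as an alkene; C1 and C10 are the two carbons of an alkyne joined to C5 through the three-carbon chain C2–C3–C4.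
4. The acyclic precursor carries only the C7′/C4 stereodiad, built on a temporary dihydrocoumarin ring: organocatalytic Friedel–Crafts/hemiacetalisation (C7′), two lactone-enolate alkylations (C4), lactol olefination (vinylcyclopropane, phenol released).
5. Ring order: arene (bought) → temporary lactone → cyclopentane + cycloheptane (key step) → oxepane → cyclopropane.

Key step: step 11

Remark: terpenoid carbons are numbered as in aromadendrane (C1 O-bearing ring-fusion carbon; C2, C3 CH2; C4 quaternary carbon with C15H3; C5 ring-fusion CH; C6, C7 cyclopropane CH; C8, C9 CH2; C10 CH with C14H3; C11 CMe2) and C7′ is the benzylic CH; 3,5-bis(benzyloxy)phenol is assumed to be a catalogue chemical, and benzyl ethers are used so that the phenols can be freed by hydrogenolysis without harm to the tertiary alkyl aryl ether.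

**Route**

Step 1
Reactants: 1 4-methylpent-1-ene; 2 (E)-but-2-enal
Product: 3 (E)-5-methylhex-2-enal
Conditions: second-generation Grubbs catalyst [RuCl2(H2IMes)(PCy3)(=CHPh)] (2 mol %), 2 (3 equiv), CH2Cl2, 40 °C
Reagents that add atoms: none
Why: Olefin cross-metathesis of a terminal alkene with crotonaldehyde, which should give the (E)-enal with loss of propene.

Step 2
Reactants: 3 (E)-5-methylhex-2-enal; 4 3,5-bis(benzyloxy)phenol
Product: 5 (4R)-5,7-bis(benzyloxy)-4-(2-methylpropyl)chroman-2-ol (mixture of C2 anomers)
Conditions: (S)-α,α-diphenylprolinol trimethylsilyl ether (20 mol %), PhCO2H (20 mol %), toluene, 0 °C → rt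
Reagents that add atoms: none
Why: Iminium-catalysed enantioselective Friedel–Crafts alkylation of an electron-rich phenol with an enal followed by hemiacetalisation (known for 3,5-dialkoxyphenols and naphthols); the diphenyl(silyloxy)methyl group shields one face of the (E)-iminium, so the ring carbon ortho to OH should add to the exposed Re face of the β-carbon and give the 4R centre (C7′ of the target).

Step 3
Reactants: 5 (4R)-5,7-bis(benzyloxy)-4-(2-methylpropyl)chroman-2-ol
Product: 6 (4R)-5,7-bis(benzyloxy)-4-(2-methylpropyl)chroman-2-one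
Conditions: PhI(OAc)2 (1.2 equiv), TEMPO (10 mol %), CH2Cl2, rt
Reagents that add atoms: none
Why: Oxoammonium (TEMPO/PhI(OAc)2) oxidation of a lactol to the lactone, which touches no stereocentre.

Step 4
Reactants: 6 (4R)-5,7-bis(benzyloxy)-4-(2-methylpropyl)chroman-2-one
Product: 7 (3R,4R)-5,7-bis(benzyloxy)-3-methyl-4-(2-methylpropyl)chroman-2-one (3,4-trans)
Conditions: LiN(SiMe3)2, THF, −78 °C; MeI, −78 → −40 °C
Reagents that add atoms: iodomethane (CI)
Why: Lactone enolate alkylation in which the methyl group enters anti to the 4-isobutyl group; this centre is re-enolised in step 6, so its configuration is not critical.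

Step 5
Reactants: 8 pent-3-yn-1-ol
Product: 9 pent-3-yn-1-yl trifluoromethanesulfonate
Conditions: Tf2O, pyridine, CH2Cl2, −78 → −20 °C (used directly)
Reagents that add atoms: trifluoromethanesulfonic anhydride (O=S(=O)(OS(=O)(=O)C(F)(F)F)C(F)(F)F)
Why: O-Sulfonylation of a primary alcohol; the triflate is chosen because homopropargylic halides react too slowly and eliminate with hindered enolates.

Step 6
Reactants: 7 (3R,4R)-5,7-bis(benzyloxy)-3-methyl-4-(2-methylpropyl)chroman-2-one; 9 pent-3-yn-1-yl trifluoromethanesulfonate
Product: 10 (3R,4S)-5,7-bis(benzyloxy)-3-methyl-4-(2-methylpropyl)-3-(pent-3-yn-1-yl)chroman-2-one (isobutyl cis to methyl and trans to pentynyl)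
Conditions: LiN(i-Pr)2, THF, −78 °C; then 9, −78 → −40 °C
Reagents that add atoms: none
Why: Alkylation of the tetrasubstituted lithium enolate of a 4-substituted dihydrocoumarin with a primary triflate; the isobutyl group, held pseudoaxial by the peri 5-benzyloxy group, blocks one face, so the electrophile should enter anti to it and create the quaternary carbon (C4 of the target) with methyl cis and pentynyl trans to isobutyl.

Step 7
Reactants: 10 (3R,4S)-5,7-bis(benzyloxy)-3-methyl-4-(2-methylpropyl)-3-(pent-3-yn-1-yl)chroman-2-one
Product: 11 (3R,4S)-5,7-bis(benzyloxy)-3-methyl-4-(2-methylpropyl)-3-(pent-3-yn-1-yl)chroman-2-ol (mixture of C2 anomers)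
Conditions: i-Bu2AlH (1.1 equiv), CH2Cl2, −78 °C; aq. KNaC4H4O6
Reagents that add atoms: none
Why: Partial hydride reduction of a lactone to the lactol through a tetrahedral aluminate that is stable at low temperature; the α-carbon is quaternary and cannot epimerise.

Step 8
Reactants: 12 (bromomethyl)cyclopropane; 13 1-phenyl-1H-tetrazole-5-thiol
Product: 14 5-[(cyclopropylmethyl)sulfanyl]-1-phenyl-1H-tetrazole
Conditions: K2CO3, DMF, rt
Reagents that add atoms: none
Why: S-Alkylation (SN2) of the tetrazole thiolate by a primary bromide.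

Step 9
Reactants: 14 5-[(cyclopropylmethyl)sulfanyl]-1-phenyl-1H-tetrazole
Product: 15 5-[(cyclopropylmethyl)sulfonyl]-1-phenyl-1H-tetrazole
Conditions: 30% aq. H2O2, (NH4)6Mo7O24·4H2O (5 mol %), EtOH, rt
Reagents that add atoms: hydrogen peroxide (OO)
Why: Molybdate-catalysed oxidation of a sulfide to the sulfone, the standard preparation of Julia–Kocienski reagents.

Step 10
Reactants: 11 (3R,4S)-5,7-bis(benzyloxy)-3-methyl-4-(2-methylpropyl)-3-(pent-3-yn-1-yl)chroman-2-ol; 15 5-[(cyclopropylmethyl)sulfonyl]-1-phenyl-1H-tetrazole
Product: 17 3,5-bis(benzyloxy)-2-[(1E,3S,4R)-1-cyclopropyl-3,6-dimethyl-3-(pent-3-yn-1-yl)hept-1-en-4-yl]phenol, via open-chain hydroxy aldehyde 16 (not isolated)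
Conditions: 15 (2.5 equiv), KN(SiMe3)2 (2.5 equiv), DME, −60 °C; then 11, −60 °C → rt
Reagents that add atoms: none
Why: Julia–Kocienski olefination of the open-chain aldehyde tautomer of the lactol (addition, Smiles rearrangement, loss of SO2 and tetrazolone), which with a 1-phenyltetrazolyl sulfone, a potassium base and an α-quaternary aldehyde should give the E-alkene needed for the cycloaddition and releases the phenol.

Step 11
Reactants: 17 3,5-bis(benzyloxy)-2-[(1E,3S,4R)-1-cyclopropyl-3,6-dimethyl-3-(pent-3-yn-1-yl)hept-1-en-4-yl]phenol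
Product: 18 3,5-bis(benzyloxy)-2-{(1R)-1-[(3R,3aR)-3,8-dimethyl-1,2,3,3a,6,7-hexahydroazulen-3-yl]-3-methylbutyl}phenol
Conditions: [Rh(CO)2Cl]2 (5 mol %), toluene (0.02 M), 80 °C
Reagents that add atoms: none
Why: Rhodium-catalysed intramolecular (5+2) cycloaddition of a vinylcyclopropane with an alkyne: monovalent rhodium coordinates both π-systems, opens the strained cyclopropane (C7–C9 bond) to a σ,π-allyl rhodacycle, inserts the tethered alkyne and reductively eliminates, so that C1–C5 and C9–C10 form in one operation and the C6=C7 alkene appears where the cyclopropane of the target will sit. The closest known reaction type is the [Rh(CO)2Cl]2-catalysed cycloisomerisation of 1-cyclopropyl-1-en-6-ynes with three-atom carbon, oxygen or nitrogen tethers to bicyclo[5.3.0]decadienes. The cyclopentane closes through the tether C2–C3–C4 (exo closure at both the alkyne and the alkene, C10 and C6 staying outside the five-membered ring), and the cycloheptadiene closes by ring expansion of the metallacycle on cyclopropane cleavage followed by C9–C10 reductive elimination. C5, the only new stereocentre, is controlled by the neighbouring quaternary C4: the C6 arm should be placed syn to the small methyl group and anti to the bulky CH(i-Bu)Ar group, which leaves H-5 cis to C7′ as the later oxygen bridge requires. The step needs (5+2) selectivity over alkyne oligomerisation and ene pathways and a reactive s-cis alkenylcyclopropane; the intramolecular tether, the Thorpe–Ingold effect of C4, the E geometry of C5=C6 and the unsubstituted cyclopropane (both distal C–C bonds equivalent, so no regiochemical question) secure this, and the phenol and benzyl ethers are spectators.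

Step 12
Reactants: 18 3,5-bis(benzyloxy)-2-{(1R)-1-[(3R,3aR)-3,8-dimethyl-1,2,3,3a,6,7-hexahydroazulen-3-yl]-3-methylbutyl}phenol
Product: 19 bridged tetracyclic ether (C1–O bond closed; C6=C7 retained; two benzyl ethers; 1S,4R,5R,10S,7′R; O-1 cis to H-5 and to C14H3)
Conditions: TfOH (5 mol %), CH2Cl2, −78 → −40 °C
Reagents that add atoms: none
Why: Brønsted acid-catalysed intramolecular hydroalkoxylation (phenol–alkene cycloetherification) of the tetrasubstituted C1=C10 alkene, which is protonated in preference to the disubstituted C6=C7 alkene; ring size (seven- versus eight-membered) directs oxygen to C1, the C7′–C4 tether lets the phenol reach only the α face of C1 (O-1 cis to H-5), and the proton should be taken up at C10 on the opposite β face (anti addition as in Stork–Eschenmoser cyclisations), which sets C10 with C14H3 cis to O-1.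

Step 13
Reactants: 19 bridged tetracyclic ether
Product: 20 11,11-dibromo tetracycle (dibromocyclopropane fused on C6–C7, syn to H-5; 1S,4R,5R,6S,7R,10S,7′R, the descriptor at C6 differing from the target only through the bromine priorities)
Conditions: CHBr3, KOt-Bu, pentane, 0 °C → rt
Reagents that add atoms: bromoform (BrC(Br)Br)
Why: Dibromocarbene [2+1] cycloaddition (carbene from CHBr3 by α-elimination) to the only alkene left; the carbene should approach the convex α face of the cis-fused bicyclo[5.3.0] unit, syn to H-5 and away from the C2–C3 bridge and C4, which sets C6 and C7.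

Step 14
Reactants: 20 11,11-dibromo tetracycle
Product: 21 bis(benzyl) ether of the deformyl target (gem-dimethylcyclopropane; 1S,4R,5R,6R,7R,10S,7′R)
Conditions: Me2CuLi (from MeLi and CuI, 5 equiv), Et2O, −40 → 0 °C; then MeI (excess), 0 °C → rt
Reagents that add atoms: lithium dimethylcuprate ([Li+].C[Cu-]C); iodomethane (CI)
Why: Corey–Posner-type gem-dimethylation of a gem-dibromocyclopropane, in which bromine–copper exchange, a 1,2-methyl shift on copper and capture of the resulting cyclopropylcopper by MeI replace both bromines by methyl groups and leave C6 and C7 untouched.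

Step 15
Reactants: 21 bis(benzyl) ether of the deformyl target
Product: 22 deformyl target (free diphenol; 1S,4R,5R,6R,7R,10S,7′R)
Conditions: H2 (1 atm), Pd/C (10 wt %), EtOAc, rt
Reagents that add atoms: none
Why: Heterogeneous hydrogenolysis of the two benzyl aryl ethers; no alkene remains, and the trialkyl cyclopropane and the tertiary alkyl aryl ether should not be hydrogenolysed under these conditions.

Step 16
Reactants: 22 deformyl target
Product: 24 target CNP0189833.2 (1S,4R,5R,6R,7R,10S,7′R), via bis-iminium dichloride 23 (not isolated)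
Conditions: POCl3 (6 equiv), DMF, 0 → 50 °C; then H2O, 50 °C
Reagents that add atoms: N,N-dimethylformamide (CN(C)C=O); water (O)
Why: Double Vilsmeier–Haack formylation of the phloroglucinol-type ring at its two free positions, each ortho or para to the free hydroxyl groups, followed by hydrolysis of the bis-iminium salt; these conditions are milder towards the tertiary ether than Lewis acid-mediated formylations.

**Compound list**

1 | 4-methylpent-1-ene | C=CCC(C)C | starting material
2 | (E)-but-2-enal | C/C=C/C=O | starting material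
3 | (E)-5-methylhex-2-enal | CC(C)C/C=C/C=O | intermediate
4 | 3,5-bis(benzyloxy)phenol | Oc1cc(OCc2ccccc2)cc(OCc2ccccc2)c1 | starting material
5 | (4R)-5,7-bis(benzyloxy)-4-(2-methylpropyl)chroman-2-ol | CC(C)C[C@@H]1CC(O)Oc2cc(OCc3ccccc3)cc(OCc3ccccc3)c12 | intermediate
6 | (4R)-5,7-bis(benzyloxy)-4-(2-methylpropyl)chroman-2-one | CC(C)C[C@@H]1CC(=O)Oc2cc(OCc3ccccc3)cc(OCc3ccccc3)c12 | intermediate
7 | (3R,4R)-5,7-bis(benzyloxy)-3-methyl-4-(2-methylpropyl)chroman-2-one | CC(C)C[C@@H]1[C@@H](C)C(=O)Oc2cc(OCc3ccccc3)cc(OCc3ccccc3)c12 | intermediate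
8 | pent-3-yn-1-ol | CC#CCCO | starting material
9 | pent-3-yn-1-yl trifluoromethanesulfonate | CC#CCCOS(=O)(=O)C(F)(F)F | intermediate
10 | (3R,4S)-5,7-bis(benzyloxy)-3-methyl-4-(2-methylpropyl)-3-(pent-3-yn-1-yl)chroman-2-one | CC(C)C[C@@H]1[C@@](C)(CCC#CC)C(=O)Oc2cc(OCc3ccccc3)cc(OCc3ccccc3)c12 | intermediate
11 | (3R,4S)-5,7-bis(benzyloxy)-3-methyl-4-(2-methylpropyl)-3-(pent-3-yn-1-yl)chroman-2-ol | CC(C)C[C@@H]1[C@@](C)(CCC#CC)C(O)Oc2cc(OCc3ccccc3)cc(OCc3ccccc3)c12 | intermediate
12 | (bromomethyl)cyclopropane | BrCC1CC1 | starting material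
13 | 1-phenyl-1H-tetrazole-5-thiol | Sc1nnnn1-c1ccccc1 | starting material
14 | 5-[(cyclopropylmethyl)sulfanyl]-1-phenyl-1H-tetrazole | C1CC1CSc1nnnn1-c1ccccc1 | intermediate
15 | 5-[(cyclopropylmethyl)sulfonyl]-1-phenyl-1H-tetrazole | O=S(=O)(CC1CC1)c1nnnn1-c1ccccc1 | intermediate
16 | (2R,3S)-3-[2,4-bis(benzyloxy)-6-hydroxyphenyl]-2,5-dimethyl-2-(pent-3-yn-1-yl)hexanal (open-chain hydroxy aldehyde) | CC(C)C[C@@H](c1c(O)cc(OCc2ccccc2)cc1OCc1ccccc1)[C@@](C)(CCC#CC)C=O | intermediate
17 | 3,5-bis(benzyloxy)-2-[(1E,3S,4R)-1-cyclopropyl-3,6-dimethyl-3-(pent-3-yn-1-yl)hept-1-en-4-yl]phenol | CC(C)C[C@@H](c1c(O)cc(OCc2ccccc2)cc1OCc1ccccc1)[C@@](C)(CCC#CC)/C=C/C1CC1 | intermediate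
18 | 3,5-bis(benzyloxy)-2-{(1R)-1-[(3R,3aR)-3,8-dimethyl-1,2,3,3a,6,7-hexahydroazulen-3-yl]-3-methylbutyl}phenol | CC(C)C[C@@H](c1c(O)cc(OCc2ccccc2)cc1OCc1ccccc1)[C@@]1(C)CCC2=C(C)CCC=C[C@H]12 | intermediate
19 | bridged tetracyclic ether with C6=C7 alkene and two benzyl ethers (1S,4R,5R,10S,7′R) | CC(C)C[C@H]1c2c(OCc3ccccc3)cc(OCc3ccccc3)cc2O[C@]23CC[C@@]1(C)[C@H]2C=CCC[C@@H]3C | intermediate
20 | 11,11-dibromo tetracycle with two benzyl ethers (1S,4R,5R,6S,7R,10S,7′R) | CC(C)C[C@H]1c2c(OCc3ccccc3)cc(OCc3ccccc3)cc2O[C@]23CC[C@@]1(C)[C@H]2[C@H]1[C@@H](CC[C@@H]3C)C1(Br)Br | intermediate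
21 | bis(benzyl) ether of the deformyl target (1S,4R,5R,6R,7R,10S,7′R) | CC(C)C[C@H]1c2c(OCc3ccccc3)cc(OCc3ccccc3)cc2O[C@]23CC[C@@]1(C)[C@H]2[C@H]1[C@@H](CC[C@@H]3C)C1(C)C | intermediate
22 | deformyl target, free diphenol (1S,4R,5R,6R,7R,10S,7′R) | CC(C)C[C@H]1c2c(O)cc(O)cc2O[C@]23CC[C@@]1(C)[C@H]2[C@H]1[C@@H](CC[C@@H]3C)C1(C)C | intermediate
23 | bis(N,N-dimethyliminium) dichloride of the target | CC(C)C[C@H]1c2c(O)c(C=[N+](C)C)c(O)c(C=[N+](C)C)c2O[C@]23CC[C@@]1(C)[C@H]2[C@H]1[C@@H](CC[C@@H]3C)C1(C)C.[Cl-].[Cl-] | intermediate
24 | CNP0189833.2 (1S,4R,5R,6R,7R,10S,7′R) | CC(C)C[C@H]1c2c(O)c(C=O)c(O)c(C=O)c2O[C@]23CC[C@@]1(C)[C@H]2[C@H]1[C@@H](CC[C@@H]3C)C1(C)C | target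

**Step count**

Total: 16 steps. Longest linear sequence: 13 steps (steps 1–4, 6, 7, 10–16).

**Three steps most likely to fail**

1. Step 12 (oxepane closure). What may go wrong: a 1,2-hydride shift from C5 into the C1 carbocation before the phenol closes, which would lead to ring closure at C5 or to isomerisation of the skipped diene, or proton uptake at C10 without face control. Fallback: a radical–polar crossover hydroalkoxylation (Mukaiyama-type hydrogen-atom transfer) that never passes through a free carbocation. It sets out from 18 and would be run with [N,N′-bis(3,5-di-tert-butylsalicylidene)-1,2-cyclohexanediaminato]cobalt (divalent cobalt, 5 mol %), N-fluoro-2,4,6-trimethylpyridinium tetrafluoroborate and PhSiH3 in PhCF3 at rt. The cobalt hydride should deliver a hydrogen atom to C10 of the tetrasubstituted alkene (tertiary radical at C1; the disubstituted C6=C7 alkene is a poor acceptor), and the radical is captured and oxidised on cobalt and displaced by the tethered phenol from the α face. The fallback comes back to the route at 19; new compounds on its way: none F0.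

2. Step 11 (key cycloaddition). What may go wrong: poor facial discrimination at C5 next to the quaternary carbon, or slow turnover caused by binding of the free phenol to rhodium and by the hindered neopentyl-type alkene. Fallback: substrate and reagent control are changed together. It sets out from 17, which is silylated (t-BuMe2SiCl, imidazole, DMF) to the tert-butyldimethylsilyl ether of 17 F1. F1 is cyclised with a cationic monovalent rhodium catalyst carrying a chiral diphosphine ([Rh(cod)2]SbF6 with the BINAP enantiomer that matches the substrate bias, ClCH2CH2Cl, rt → 60 °C), a known enantioselective variant of the same cycloaddition, so that the catalyst reinforces the preference set by C4 and the larger silyloxyaryl group enlarges the steric difference at C4. This gives the tert-butyldimethylsilyl ether of 18 F2, and desilylation (n-Bu4NF, THF, 0 °C) comes back to the route at 18.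

3. Step 2 (enantioselective Friedel–Crafts/hemiacetalisation). What may go wrong: C-alkylation at the ring carbon para to the hydroxyl group, competing O-addition to the iminium ion, or erosion of enantioselectivity with the β-branched aliphatic enal. Fallback: the C7′ centre is set by conjugate addition to a coumarin instead. It sets out from 4, which is converted with ethyl propiolate under palladium catalysis (Pd2(dba)3·CHCl3, zerovalent palladium, HCO2H, NaOAc, rt; hydroarylation then lactonisation) into 5,7-bis(benzyloxy)-2H-chromen-2-one F3. Copper-catalysed enantioselective conjugate addition of i-BuMgBr to F3 (CuBr·SMe2 5 mol %, a reversed Josiphos-type ferrocenyl diphosphine of the enantiomeric series that gives the 4R product, t-BuOMe, −72 °C) then comes back to the route at lactone 6, so that steps 1 and 3 are not needed.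

**Further compounds**

F0 | step 12 | none | none
F1 | step 11 | tert-butyldimethylsilyl ether of 17 | CC(C)C[C@@H](c1c(O[Si](C)(C)C(C)(C)C)cc(OCc2ccccc2)cc1OCc1ccccc1)[C@@](C)(CCC#CC)/C=C/C1CC1
F2 | step 11 | tert-butyldimethylsilyl ether of 18 | CC(C)C[C@@H](c1c(O[Si](C)(C)C(C)(C)C)cc(OCc2ccccc2)cc1OCc1ccccc1)[C@@]1(C)CCC2=C(C)CCC=C[C@H]12
F3 | step 2 | 5,7-bis(benzyloxy)-2H-chromen-2-one | O=c1ccc2c(OCc3ccccc3)cc(OCc3ccccc3)cc2o1
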